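Late in both earlier runs the J readings level off, so that is where we begin with your quick question, and with your hunch that more X ought to leave less J at the end.

| setting | amber | red | south-east | north | south-west |
|---|---|---|---|---|---|
| G | 0.20 M | 0.20 M | 0.20 M | 0.20 M | 0.20 M |
| E | 0.20 M | 0.20 M | 0.200 M | 0.200 M | 0.200 M |
| X | 0.0044 M | 0.012 M | 0.00400 M | 0.00600 M | 0.0100 M |
| remark | run made earlier | run made earlier |  |  |  |
| time |  |  | 20 min | 20 min | 20 min |

- amber (time / min: J / %): 3.00: 61.1; 6.00: 58.8; 8.00: 57.7; 12.0: 57.9; 15.0: 57.4; 20.0: 58.2
- red (time / min: J / %): 1.50: 65.9; 2.50: 62.0; 4.00: 59.3; 6.00: 58.5; 8.00: 58.1; 12.0: 57.6; 20.0: 57.1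

(scatter of a reading: 0.5 percentage points)

- candidate steps: E + X -> Q; J <-> Z; G + E -> D; G + E -> J
- "hardly changes" means that all values lie within two and a half points (for a concentration: within two and a half percent of the largest)

- [J] at the end for south-east, north, south-west, in this order
- how that number moves from the first to the last of them (falls, then rises / falls all the way / hardly changes / rises all the way / rises, then falls)

We take the mean of the flat tail of each run, from 12.0 min onward: amber gives 57.8 % and red gives 57.4 %. Red carries 2.73 times the X of amber, yet the two means differ by 0.40 percentage points, and one reading scatters by 0.5 points, so these readings show no difference beyond their scatter.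

The mean of the two, 57.6 %, is the quantity we carry: the plateau share, the fraction of the G charged that stands as J once the readings level off, which is an equilibrium yield if J and Z do exchange. With G and E charged as in these runs, we reckon J at the end as that share times the G charged, which gives 0.115 M.

The new flasks should reach that tail, because the earlier runs had levelled off within their scatter by 12.0 min, sooner than the 20 min asked. South-east holds just less X than amber, while north and south-west lie between amber and red.

Our forecast is therefore 0.115 M, 0.115 M and 0.115 M, and the row hardly changes, on this ground: “X changes how fast J falls, not where it ends”.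

The flasks give 0.115 M, 0.115 M and 0.115 M, and from first to last the number hardly changes.

    E + X → Q (k = 0.0940 M⁻¹ s⁻¹)
    J ⇌ Z (K = 0.270, k = 0.00170 s⁻¹)
    G + E → D, rate k3*[G] as long as [E] is above zero (k = 0.0430 s⁻¹)
    G + E → J (k = 1.80 M⁻¹ s⁻¹)

In south-east the relaxation half-life of J and Z, both directions together, is 1.44 min, short against the 20 min of the run. South-west has the most X of the new flasks; the plateau share times its G charge again gives 0.115 M, and at 20.0 min south-west holds J at 57.4 % of the G charged.

(All runs are simulated with constants of no real substance; the scatter is artificial.)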